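Start from the balance. In the winter run, starting material plus target make 99.5 % of the charge at 12.0 h and 96.6 % at 15.0 h, a gap of 3.4 percentage points against a scatter of 1 point per reading. So up to the gap you may count one target for each starting material lost. I also assume that one second substrate goes with it, which this single run cannot show.

- winter: starting material 0.10 M; second substrate 0.090 M; precatalyst 1.2 µM; run made earlier
- flask: starting material 0.10 M; second substrate 0.0600 M; precatalyst 1.2 µM; time 6.0 d

winter run (percent of the starting material charged)

| time / h | target / % | starting material / % |
|---|---|---|
| 2.00 | 1.9 | 99.2 |
| 4.00 | 3.3 | 96.5 |
| 6.00 | 6.0 | 93.8 |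
| 8.00 | 8.7 | 91.7 |
| 10.0 | 12.3 | 88.0 |
| 12.0 | 15.3 | 84.2 |
| 15.0 | 16.6 | 80.0 |

(readings scatter by 1 percentage point)

1. time up to 6.0 d at which target stands highest
2. the amount of target, in percent of the starting material charged, at that time
3. earliest time at which at least nineteen twentieths of that best amount are there, in d
4. latest time at which they still are, in d

- the analysis behind the earlier runs scatters by 1 percentage point, standard deviation

Now put the flask on a ladder of times. The lowest rung is 0.62 d: by then the winter run has lost starting material at an average fraction of the charge of 0.0133 /h, and the gap first shows. In this flask the second substrate is charged at 0.600 of the starting material, which makes it the limiting reagent. Carry the stop line: the fraction of starting material left once one-for-one use has taken the whole charge of second substrate, 40.0 %.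

My own reckoning is that at the winter rate this flask reaches the line in 1.88 d, later than the first rung. The top rung, 6.0 d, is 3.19 times that, so whatever opened the gap has days to work on target. The line bounds conversion, not target: from 12.0 h to 15.0 h the readings show target up 1.3 points while starting material fell 4.2 points. I therefore look for a peak before 1.88 d, then a fall.

The forecast differs: 50 % at 4.5 d, with the span from 3 d to 6 d, “a broad maximum late in the window”.

The flask gives 18.4 % at 1.29 d, and the asked span runs from 0.980 d to 1.70 d, so stop inside it. At the best time side product already stands at 13.6 %. At 6.00 d starting material is 40.1 %, on the line of 40.0 %, with 0.124 % of the second substrate's own charge left, while target is 3.18 % and side product 53.1 %.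

    starting material + free enzyme ⇌ first complex (K = 38.0 /M, k = 6000 /M/s)
    first complex → loaded enzyme + first product (k = 2.00 /s)
    second substrate + loaded enzyme ⇌ second complex (K = 11.0 /M, k = 11000 /M/s)
    second complex → free enzyme + target (k = 1.20 /s)
    target + free enzyme ⇌ isomer of the product + free enzyme, rate k5*[free enzyme]*[target] forward; the back reaction follows from the equilibrium constant (K = 15.0, k = 22.0 /M/s)
    target + first product → side product (k = 6.80 × 10⁻⁴ /M/s)
    second substrate + precatalyst → free enzyme + spent reagent (k = 9.90 × 10⁻⁴ /M/s)

Take a neighbour flask, the same recipe with second substrate at 0.150 of the starting material: its line comes to 85.0 %. Computed, that neighbour flask ends with 85.0 % starting material, and its target reaches 7.76 % at best and stands at 3.43 % at the end.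

Readings and results were generated by integration on assumed constants; scatter was added.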